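**Retrosynthetic overview** (squalene numbering: ring = C2(Me2)–C3(OH)–C4–C5=C6(Me)–C7(H)(side chain))
1. The only ring is closed last, at C5=C6, by RCM of the unprotected acyclic hexaenol 13 with loss of propene. This avoids both the biomimetic epoxide/polyene C2–C7 cyclisation and a C15 + C15 allyl–allyl coupling.
2. C3–OH and the C3–C4 bond come from Brown allylation of the neopentyl aldehyde 12.
3. The C2–C7 bond, quaternary C2 and the C7 stereocentre come from a Johnson–Claisen of (S)-allylic alcohol 9 with an orthoisobutyrate. The donor carbinol carbon later leaves as propene, so the chirality relay is traceless.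
4. Alcohol 9 comes from a B-alkyl Suzuki coupling (C9–C10) of dienol 8, made from (S)-but-3-yn-2-ol, with E-vinyl iodide 4, made from farnesyl bromide.

Assumption: (2E,6E)-farnesyl bromide, (S)-but-3-yn-2-ol, vinyl-Bpin and trimethyl orthoisobutyrate are taken as catalogue chemicals.

**Step 1**
Reactants: 1 (2E,6E)-farnesyl bromide; 2 propargyl bromide
Product: 3 (6E,10E)-7,11,15-trimethylhexadeca-6,10,14-trien-2-yne (farnesyl–CH2–C≡C–CH3)
Conditions: 2, n-BuLi (2 equiv), TMEDA, Et2O/hexane, −78 °C; add 1, −78 °C → rt; then MeI, THF/DMPU, 0 °C → rt (one pot)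
Reagents that add atoms: propargyl bromide (2), C#CCBr; iodomethane, CI
Why: 1,3-dilithiopropyne reacts at its propargylic carbon by clean SN2 on the primary allylic bromide with E geometry retained, and the remaining lithium acetylide is then C-methylated (propargylation followed by acetylide alkylation).

**Step 2**
Reactants: 3
Product: 4 (2E,6E,10E)-2-iodo-7,11,15-trimethylhexadeca-2,6,10,14-tetraene
Conditions: Cp2Zr(H)Cl (2.5 equiv), THF, rt → 45 °C; I2, −78 → 0 °C, dark
Reagents that add atoms: iodine, II
Why: Schwartz hydrozirconation adds H–Zr syn and ignores trisubstituted alkenes; excess reagent equilibrates Zr to the less hindered methyl-bearing carbon (about 9:1 or better, minor isomer removed by chromatography), and iodinolysis with retention fixes the E C10=C11 geometry.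

**Step 3**
Reactants: 5 (S)-but-3-yn-2-ol
Product: 6 (2S,3E)-4-iodo-3-methylbut-3-en-2-ol
Conditions: Me3Al (3 equiv), Cp2ZrCl2 (0.3 equiv), CH2Cl2, 0 °C → rt; I2, THF, −30 °C
Reagents that add atoms: trimethylaluminium, C[Al](C)C; iodine, II
Why: Negishi Zr-catalysed carboalumination adds Me–Al syn with Me at the internal carbon, iodinolysis proceeds with retention to give the E-iodide, and the carbinol stereocentre (carried as its Al alkoxide) is untouched.

**Step 4**
Reactants: 6; 7 vinylboronic acid pinacol ester
Product: 8 (2S,3E)-3-methylhexa-3,5-dien-2-ol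
Conditions: Pd(dppf)Cl2 (3 mol %), K3PO4, THF/H2O, 45 °C
Reagents that add atoms: vinyl-Bpin (7), C=CB1OC(C)(C)C(C)(C)O1
Why: Suzuki–Miyaura vinylation of an alkenyl iodide retains the olefin geometry and tolerates the free secondary alcohol under basic conditions.

**Step 5**
Reactants: 8; 4
Product: 9 (2S,3E,7E,11E,15E)-3,7,12,16,20-pentamethylhenicosa-3,7,11,15,19-pentaen-2-ol
Conditions: 8, 9-BBN-H (2.2 equiv), THF, 0 °C → rt; then 4, Pd(dppf)Cl2 (5 mol %), AsPh3, Cs2CO3, DMF/H2O, rt
Reagents that add atoms: none (9-BBN delivers only H)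
Why: the first equivalent of 9-BBN masks the OH as a borinate, the second hydroborates only the terminal vinyl CH2 of the diene, and B-alkyl Suzuki–Miyaura coupling with the α-methyl vinyl iodide forms C9–C10 with retention of E geometry.

**Step 6**
Reactants: 9; 10 trimethyl orthoisobutyrate
Product: 11 methyl (3R,6E,10E,14E)-3-[(2E)-but-2-en-2-yl]-2,2,6,11,15,19-hexamethylicosa-6,10,14,18-tetraenoate
Conditions: 10 (10 equiv), EtCO2H (10 mol %), xylenes, 140 °C, MeOH distilled off
Reagents that add atoms: trimethyl orthoisobutyrate (10), CC(C)C(OC)(OC)OC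
Why: in this Johnson orthoester Claisen the ketene acetal Me2C=C(OMe)O-allyl has no E/Z issue and rearranges suprafacially with the carbinol methyl equatorial (axial would clash with OMe), so the (S)-carbinol on the E-alkene is relayed into (R)-C7 while the quaternary C2–C7 bond and an E-butenyl group are formed.

**Step 7**
Reactants: 11
Product: 12 (3R,6E,10E,14E)-3-[(2E)-but-2-en-2-yl]-2,2,6,11,15,19-hexamethylicosa-6,10,14,18-tetraenal
Conditions: DIBAL-H (1.1 equiv), CH2Cl2, −78 °C; Rochelle salt
Reagents that add atoms: none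
Why: in this partial ester reduction the aluminium hemiacetal of the neopentyl ester persists at −78 °C; C2 is quaternary, so nothing can enolise or epimerise, and the alkenes are inert.

**Step 8**
Reactants: 12
Product: 13 (4S,6R,9E,13E,17E)-6-[(2E)-but-2-en-2-yl]-5,5,9,14,18,22-hexamethyltricosa-1,9,13,17,21-pentaen-4-ol
Conditions: (−)-Ipc2B(allyl) [from (−)-Ipc2BOMe, (+)-α-pinene series, + allylMgBr], Et2O, −78 → −40 °C; NaOH, H2O2
Reagents that add atoms: allylmagnesium bromide (allyl source), C=CC[Mg]Br, delivered as B-allyldiisopinocampheylborane, C=CCB(C1CC2CC(C1C)C2(C)C)C1CC2CC(C1C)C2(C)C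
Why: Brown asymmetric allylboration through a Zimmerman–Traxler chair delivers allyl to the Si face of pivaldehyde-type aldehydes to give the (S)-carbinol, and reagent control overrides the remote C7 centre.

**Step 9 (key step)**
Reactants: 13
Product: 14 camelliol C, (1S,5R)-4,6,6-trimethyl-5-[(3E,7E,11E)-3,8,12,16-tetramethylheptadeca-3,7,11,15-tetraen-1-yl]cyclohex-3-en-1-ol
Conditions: Hoveyda–Grubbs II (7.5 mol %), 1,4-benzoquinone (15 mol %), PhMe (2 mM), 70 °C, Ar sparge (−propene)
Reagents that add atoms: none
Why: in this ring-closing metathesis Ru loads on the only monosubstituted alkene and, helped by the gem-dimethyl effect, closes the six-membered ring onto the proximal butenyl group far faster than any 8- or 9-membered, macrocyclic or intermolecular reaction with the chain trisubstituted alkenes; this places the ring alkene unambiguously at C5=C6, touches no stereocentre and leaves the OH and side chain cis.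

**Compound list**
1 | (2E,6E)-farnesyl bromide | CC(C)=CCC/C(C)=C/CC/C(C)=C/CBr | starting material
2 | propargyl bromide | C#CCBr | starting material
3 | (6E,10E)-7,11,15-trimethylhexadeca-6,10,14-trien-2-yne | CC#CCC/C=C(\C)CC/C=C(\C)CCC=C(C)C | intermediate
4 | (2E,6E,10E)-2-iodo-7,11,15-trimethylhexadeca-2,6,10,14-tetraene | I/C(C)=C/CC/C=C(\C)CC/C=C(\C)CCC=C(C)C | intermediate
5 | (S)-but-3-yn-2-ol | C[C@H](O)C#C | starting material
6 | (2S,3E)-4-iodo-3-methylbut-3-en-2-ol | C[C@H](O)/C(C)=C/I | intermediate
7 | vinylboronic acid pinacol ester | C=CB1OC(C)(C)C(C)(C)O1 | starting material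
8 | (2S,3E)-3-methylhexa-3,5-dien-2-ol | C[C@H](O)/C(C)=C/C=C | intermediate
9 | (2S,3E,7E,11E,15E)-3,7,12,16,20-pentamethylhenicosa-3,7,11,15,19-pentaen-2-ol | C[C@H](O)/C(C)=C/CC/C(C)=C/CC/C=C(\C)CC/C=C(\C)CCC=C(C)C | intermediate
10 | trimethyl orthoisobutyrate | CC(C)C(OC)(OC)OC | starting material
11 | methyl (3R,6E,10E,14E)-3-[(2E)-but-2-en-2-yl]-2,2,6,11,15,19-hexamethylicosa-6,10,14,18-tetraenoate | COC(=O)C(C)(C)[C@H](CC/C(C)=C/CC/C=C(\C)CC/C=C(\C)CCC=C(C)C)/C(C)=C/C | intermediate
12 | (3R,6E,10E,14E)-3-[(2E)-but-2-en-2-yl]-2,2,6,11,15,19-hexamethylicosa-6,10,14,18-tetraenal | O=CC(C)(C)[C@H](CC/C(C)=C/CC/C=C(\C)CC/C=C(\C)CCC=C(C)C)/C(C)=C/C | intermediate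
13 | (4S,6R,9E,13E,17E)-6-[(2E)-but-2-en-2-yl]-5,5,9,14,18,22-hexamethyltricosa-1,9,13,17,21-pentaen-4-ol | C=CC[C@H](O)C(C)(C)[C@H](CC/C(C)=C/CC/C=C(\C)CC/C=C(\C)CCC=C(C)C)/C(C)=C/C | intermediate
14 | camelliol C | CC(C)=CCC/C(C)=C/CC/C(C)=C/CC/C=C(\C)CC[C@@H]1C(C)=CC[C@H](O)C1(C)C | target

**Total steps:** 9, with no protecting groups.
**Longest linear sequence:** 7 (steps 3→4→5→6→7→8→9; the farnesyl branch 1→2→5→…→9 is also 7).

**Three steps most likely to fail, with fallbacks**
1. **Step 9:** the RCM must close onto a hindered trisubstituted alkene in a molecule that also holds four other trisubstituted alkenes. Fallback: build the ring first and add the polyene last.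
   - Oxidise the step-5 borane of 8 to the primary alcohol and protect it as the TBS ether.
   - Run steps 6–9 on this short-arm substrate.
   - Convert the arm to the iodide, then to the B-alkyl-9-BBN, and attach 4 by B-alkyl Suzuki as the final C–C bond. The metathesis then never sees the polyene.
2. **Step 6:** the hindered orthoisobutyrate Johnson–Claisen may be slow, or the allylic alcohol may ionise under acid. Fallback: switch to the anionic manifold.
   - Acylate 9 with isobutyryl chloride.
   - Carry out an Ireland–Claisen (LDA, TMSCl, ≤60 °C), which follows the same chirality-transfer logic, to give the acid.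
   - Reduce with LiAlH4 and oxidise to reach 12.
3. **Step 2:** hydrozirconation of the methyl/n-alkyl alkyne may not be regioselective enough. Fallback: move the sp2–sp3 bond to C11–C12.
   - Make a regio-unambiguous (E)-alkenyl iodide, I–CH=C(Me)CH2CH2–, by Negishi carboalumination of a terminal alkyne on the left-hand fragment.
   - Couple it with the 9-BBN adduct of (3E,7E)-4,8,12-trimethyltrideca-1,3,7,11-tetraene, made from farnesal and Ph3P=CH2.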